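**Strategy.** The route rests on disconnecting the bond between C2 of the pyran ring (the fully substituted, oxygen-bearing carbon next to the C3=C4 unsaturation) and the adjacent CH2 of the ethylene tether to the cyclohexene ring. Because C2 is a tertiary carbinol carbon flanked by unsaturation, it is made as a propargylic carbenoid: an enantiopure aryl-butynyl carbamate is lithiated and united with the cyclohexenylethyl pinacol boronate. A stereospecific 1,2-metallate shift forms the C2–CH2 bond and the fully substituted stereocentre in one operation, and oxidation installs the C2–O bond. Semihydrogenation, then oxidation of the tetramethoxyarene to the quinone, which closes the pyran ring (O1–C8a), complete the synthesis.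

Key step: step 7

Assumption: the oxazaborolidinium ion of (R) configuration is taken to leave open the Cα-si face of bound methacrolein (formyl C–H···O binding, enal stacked on the nearby phenyl group); should the sense be the opposite, its (S) enantiomer serves in the same step.

**Step 1**
Reactants: 1 methacrolein (2-methylprop-2-enal); 2 (E)-3-methylpenta-1,3-diene
Product: 3 (1R,2S)-1,2,3-trimethylcyclohex-3-ene-1-carbaldehyde
Conditions: (R)-3,3-diphenyl-1-(2-methylphenyl)tetrahydro-1H,3H-pyrrolo[1,2-c][1,3,2]oxazaborole (10 mol %), Tf2NH (10 mol %), CH2Cl2, −78 → −40 °C; 2 as the commercial E/Z mixture in excess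
Reagents that add atoms: none
Why: Enantioselective Diels–Alder reaction under chiral oxazaborolidinium catalysis, in which the terminal methyl of the diene directs the "ortho" orientation, the endo formyl group ends up cis to the C2 methyl, the shielded enal face fixes both stereocentres at once, and only the E-diene can reach the s-cis form.

**Step 2**
Reactants: 3 (1R,2S)-1,2,3-trimethylcyclohex-3-ene-1-carbaldehyde
Product: 4 (5S,6S)-5-ethenyl-1,5,6-trimethylcyclohex-1-ene
Conditions: Ph3PCH3Br, KOtBu, THF, 0 °C → rt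
Reagents that add atoms: methyltriphenylphosphonium bromide, C[P+](c1ccccc1)(c1ccccc1)c1ccccc1.[Br-]
Why: Wittig methylenation of a non-enolisable aldehyde (fully substituted α-carbon), so neither stereocentre can epimerise.

**Step 3**
Reactants: 4 (5S,6S)-5-ethenyl-1,5,6-trimethylcyclohex-1-ene
Product: 5 4,4,5,5-tetramethyl-2-{2-[(1R,2R)-1,2,3-trimethylcyclohex-3-en-1-yl]ethyl}-1,3,2-dioxaborolane
Conditions: HBpin, [Ir(cod)Cl]2 (1.5 mol %), bis(diphenylphosphino)methane (3 mol %), CH2Cl2, rt
Reagents that add atoms: pinacolborane, CC1(C)OBOC1(C)C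
Why: Iridium-catalysed anti-Markovnikov hydroboration should place boron on the terminal carbon of the monosubstituted vinyl group and leave the trisubstituted ring alkene and both stereocentres untouched (the descriptor at the fully substituted carbon changes by priority only).

**Step 4**
Reactants: 6 1,2,4,5-tetramethoxybenzene
Product: 8 3-iodo-1,2,4,5-tetramethoxybenzene, via 2,3,5,6-tetramethoxyphenyllithium 7 (not isolated)
Conditions: nBuLi (1.05 equiv), THF, 0 °C; then I2, −78 °C → rt
Reagents that add atoms: iodine, II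
Why: Directed ortho-metalation at the ring C–H flanked by two methoxy groups, followed by iodinolysis of the aryllithium.

**Step 5**
Reactants: 8 3-iodo-1,2,4,5-tetramethoxybenzene; 9 (R)-but-3-yn-2-ol
Product: 10 (R)-4-(2,3,5,6-tetramethoxyphenyl)but-3-yn-2-ol
Conditions: PdCl2(PPh3)2 (5 mol %), CuI (10 mol %), Et3N, THF, 60 °C
Reagents that add atoms: none
Why: Sonogashira coupling of the aryl iodide with the terminal alkyne, which does not touch the chiral-pool carbinol centre.

**Step 6**
Reactants: 10 (R)-4-(2,3,5,6-tetramethoxyphenyl)but-3-yn-2-ol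
Product: 11 (R)-4-(2,3,5,6-tetramethoxyphenyl)but-3-yn-2-yl N,N-diisopropylcarbamate
Conditions: iPr2NCOCl, Et3N, DMAP (cat.), CH2Cl2, reflux
Reagents that add atoms: N,N-diisopropylcarbamoyl chloride, CC(C)N(C(C)C)C(=O)Cl
Why: O-Carbamoylation (acylation at oxygen) leaves the C–O bond and its configuration intact and installs the group that later directs lithiation and serves as leaving group.

**Step 7**
Reactants: 11 (R)-4-(2,3,5,6-tetramethoxyphenyl)but-3-yn-2-yl N,N-diisopropylcarbamate; 5 4,4,5,5-tetramethyl-2-{2-[(1R,2R)-1,2,3-trimethylcyclohex-3-en-1-yl]ethyl}-1,3,2-dioxaborolane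
Product: 15 (S)-3-methyl-1-(2,3,5,6-tetramethoxyphenyl)-5-[(1S,2R)-1,2,3-trimethylcyclohex-3-en-1-yl]pent-1-yn-3-ol, via lithiated carbamate 12 (not isolated), via lithium boronate complex 13 (not isolated), via tertiary propargylic boronic ester 14 (not isolated)
Conditions: sBuLi (1.1 equiv), TMEDA, Et2O, −78 °C, 15 min; 5, −78 °C, 1 h; MgBr2·OEt2, −78 °C → rt; then NaOH, H2O2, THF/H2O, 0 °C → rt
Reagents that add atoms: hydrogen peroxide, OO
Why: Lithiation–borylation: carbamate-directed deprotonation of 11 occurs with retention to give the α-oxygenated propargyl-lithium 12, which is borylated by 5 with retention (boronate 13); the primary alkyl group then migrates from boron to carbon antiperiplanar to the departing carbamate (1,2-metallate rearrangement, inversion at carbon), forming the bond between the carbinol carbon and the tether CH2 and creating the fully substituted centre as boronic ester 14, and oxidation replaces boron by OH with retention. The closest known reaction type is the stereospecific homologation of boronic esters with lithiated secondary propargylic (also allylic or benzylic) carbamates. No ring is closed. The new stereocentre is controlled solely by the (R)-configured carbamate carbon of 11 (retention in the borylation, inversion in the migration), which should give the (S)-alcohol; the remote centres of 5 play no part. The step needs (a) lithiation at the propargylic C–H and not at the aryl C–H between two methoxy groups, secured by the carbamate through complex-induced proximity and the far higher acidity of that site, (b) borylation at the α- and not the γ-carbon, secured by lithium held at the α-carbon by the carbamate carbonyl, (c) configurational stability of 12, for which the low temperature, the short lithiation time and the bulky di-ortho-substituted aryl cap on the alkyne are relied on, and (d) migration of carbon only, which follows because the pinacol oxygens do not migrate.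

**Step 8**
Reactants: 15 (S)-3-methyl-1-(2,3,5,6-tetramethoxyphenyl)-5-[(1S,2R)-1,2,3-trimethylcyclohex-3-en-1-yl]pent-1-yn-3-ol
Product: 16 (S,Z)-3-methyl-1-(2,3,5,6-tetramethoxyphenyl)-5-[(1S,2R)-1,2,3-trimethylcyclohex-3-en-1-yl]pent-1-en-3-ol
Conditions: H2 (1 atm), Pd/CaCO3 poisoned with Pb(OAc)2, quinoline, EtOAc, rt
Reagents that add atoms: none
Why: Lindlar semihydrogenation adds H2 syn to the alkyne and should give the Z-alkene while the trisubstituted ring alkene and the arene stay untouched.

**Step 9**
Reactants: 16 (S,Z)-3-methyl-1-(2,3,5,6-tetramethoxyphenyl)-5-[(1S,2R)-1,2,3-trimethylcyclohex-3-en-1-yl]pent-1-en-3-ol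
Product: 18 (S)-6-methoxy-2-methyl-2-{2-[(1S,2R)-1,2,3-trimethylcyclohex-3-en-1-yl]ethyl}-2H-chromene-5,8-dione (CNP0234259.2), via hydroxyalkenyl dimethoxyquinone 17 (not isolated)
Conditions: (NH4)2Ce(NO3)6 (2.5 equiv), MeCN/H2O (2:1), 0 °C; crude 17 taken on with camphorsulfonic acid (10 mol %), 4 Å molecular sieves, CH2Cl2, rt, in the dark
Reagents that add atoms: water, O
Why: Oxidative demethylation of the 1,2,4,5-tetramethoxyarene by tetravalent cerium should give the 2,5-dimethoxy-1,4-benzoquinone 17 (both para pairs lead to the same quinone), whose Z-alkene holds the tertiary hydroxyl next to the methoxy-bearing quinone carbon, so that addition–elimination (vinylogous transesterification, six-membered ring) closes the pyran ring without breaking the C2–O bond and hence with retention at C2.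

**Compound list**

1 | methacrolein (2-methylprop-2-enal) | CC(=C)C=O | starting material
2 | (E)-3-methylpenta-1,3-diene | C=C/C(C)=C/C | starting material
3 | (1R,2S)-1,2,3-trimethylcyclohex-3-ene-1-carbaldehyde | O=C[C@]1(C)CCC=C(C)[C@@H]1C | intermediate
4 | (5S,6S)-5-ethenyl-1,5,6-trimethylcyclohex-1-ene | C=C[C@]1(C)CCC=C(C)[C@@H]1C | intermediate
5 | 4,4,5,5-tetramethyl-2-{2-[(1R,2R)-1,2,3-trimethylcyclohex-3-en-1-yl]ethyl}-1,3,2-dioxaborolane | CC1(C)OB(CC[C@]2(C)CCC=C(C)[C@@H]2C)OC1(C)C | intermediate
6 | 1,2,4,5-tetramethoxybenzene | COc1cc(OC)c(OC)cc1OC | starting material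
7 | 2,3,5,6-tetramethoxyphenyllithium | [Li]c1c(OC)c(OC)cc(OC)c1OC | intermediate (not isolated)
8 | 3-iodo-1,2,4,5-tetramethoxybenzene | COc1cc(OC)c(OC)c(I)c1OC | intermediate
9 | (R)-but-3-yn-2-ol | C#C[C@@H](C)O | starting material
10 | (R)-4-(2,3,5,6-tetramethoxyphenyl)but-3-yn-2-ol | COc1cc(OC)c(OC)c(C#C[C@@H](C)O)c1OC | intermediate
11 | (R)-4-(2,3,5,6-tetramethoxyphenyl)but-3-yn-2-yl N,N-diisopropylcarbamate | COc1cc(OC)c(OC)c(C#C[C@@H](C)OC(=O)N(C(C)C)C(C)C)c1OC | intermediate
12 | lithiated carbamate: 11 with lithium in place of the carbinol hydrogen (retention) | COc1cc(OC)c(OC)c(C#C[C@@]([Li])(C)OC(=O)N(C(C)C)C(C)C)c1OC | intermediate (not isolated)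
13 | lithium pinacol boronate complex: boron bound to the carbamate-bearing propargylic carbon (in place of lithium, retention) and to the CH2 of the cyclohexenylethyl group of 5 | COc1cc(OC)c(OC)c(C#C[C@@]([B-]2(CC[C@]3(C)CCC=C(C)[C@@H]3C)OC(C)(C)C(C)(C)O2)(C)OC(=O)N(C(C)C)C(C)C)c1OC.[Li+] | intermediate (not isolated)
14 | 4,4,5,5-tetramethyl-2-{(R)-3-methyl-1-(2,3,5,6-tetramethoxyphenyl)-5-[(1S,2R)-1,2,3-trimethylcyclohex-3-en-1-yl]pent-1-yn-3-yl}-1,3,2-dioxaborolane | COc1cc(OC)c(OC)c(C#C[C@](C)(CC[C@]2(C)CCC=C(C)[C@@H]2C)B3OC(C)(C)C(C)(C)O3)c1OC | intermediate (not isolated)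
15 | (S)-3-methyl-1-(2,3,5,6-tetramethoxyphenyl)-5-[(1S,2R)-1,2,3-trimethylcyclohex-3-en-1-yl]pent-1-yn-3-ol | COc1cc(OC)c(OC)c(C#C[C@](C)(CC[C@]2(C)CCC=C(C)[C@@H]2C)O)c1OC | intermediate
16 | (S,Z)-3-methyl-1-(2,3,5,6-tetramethoxyphenyl)-5-[(1S,2R)-1,2,3-trimethylcyclohex-3-en-1-yl]pent-1-en-3-ol | COc1cc(OC)c(OC)c(/C=C\[C@](C)(CC[C@]2(C)CCC=C(C)[C@@H]2C)O)c1OC | intermediate
17 | 3-{(S,Z)-3-hydroxy-3-methyl-5-[(1S,2R)-1,2,3-trimethylcyclohex-3-en-1-yl]pent-1-en-1-yl}-2,5-dimethoxycyclohexa-2,5-diene-1,4-dione | COC1=CC(=O)C(OC)=C(/C=C\[C@](C)(CC[C@]2(C)CCC=C(C)[C@@H]2C)O)C1=O | intermediate (not isolated)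
18 | (S)-6-methoxy-2-methyl-2-{2-[(1S,2R)-1,2,3-trimethylcyclohex-3-en-1-yl]ethyl}-2H-chromene-5,8-dione (CNP0234259.2) | COC1=CC(=O)C2=C(C=C[C@](C)(CC[C@]3(C)CCC=C(C)[C@@H]3C)O2)C1=O | target

**Step count.** Total: 9 steps. Longest linear sequence: 6 steps (steps 1, 2, 3, 7, 8, 9; the arene branch, steps 4, 5, 6, 7, 8, 9, is equally long).

**Steps most likely to fail**

1. Step 7. The lithiated aryl-alkynyl carbamate may racemise through its allenyl-lithium form before it is borylated, the arene may be lithiated in competition, or boron may be taken up at the γ-carbon; each would erode the configuration or the yield at C2. Fallback (union with a silyl-capped carbenoid, arene attached afterwards), setting out from 5 and coming back at 15: commercial (R)-4-(trimethylsilyl)but-3-yn-2-ol is carbamoylated (iPr2NCOCl, Et3N) to (R)-4-(trimethylsilyl)but-3-yn-2-yl N,N-diisopropylcarbamate F1, the substrate class for which this homologation is best established. Lithiation (sBuLi, TMEDA, Et2O, −78 °C), borylation with 5, 1,2-migration and NaOH/H2O2 oxidation should give (S)-3-methyl-1-(trimethylsilyl)-5-[(1S,2R)-1,2,3-trimethylcyclohex-3-en-1-yl]pent-1-yn-3-ol F2. K2CO3 in MeOH removes the silyl group to give (S)-3-methyl-5-[(1S,2R)-1,2,3-trimethylcyclohex-3-en-1-yl]pent-1-yn-3-ol F3, and Sonogashira coupling of F3 with 8 (PdCl2(PPh3)2, CuI, Et3N) returns to 15.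

2. Step 1. The cycloaddition may show insufficient facial discrimination, or the diene may add in the exo mode or with the reversed orientation, so that the two ring stereocentres are not set cleanly. Fallback (resolution in place of asymmetric catalysis), setting out from 1 and 2 and coming back at 3: EtAlCl2-promoted Diels–Alder reaction gives racemic (1R*,2S*)-1,2,3-trimethylcyclohex-3-ene-1-carbaldehyde F4, and NaBH4 reduction gives racemic [(1R*,2S*)-1,2,3-trimethylcyclohex-3-en-1-yl]methanol F5. Esterification with (S)-2-methoxy-2-phenylacetic acid (DCC, DMAP) and separation of the diastereomers by chromatography or crystallisation should give [(1R,2S)-1,2,3-trimethylcyclohex-3-en-1-yl]methyl (S)-2-methoxy-2-phenylacetate F6. LiOH cleavage gives [(1R,2S)-1,2,3-trimethylcyclohex-3-en-1-yl]methanol F7, and Swern oxidation returns to 3.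

3. Step 9. Before the arene is oxidised, the acidic medium may ionise the electron-rich tertiary allylic carbinol of 16 (loss of configuration at C2 or dehydration), and the alkenes may be over-oxidised. Fallback (oxidation before semihydrogenation), setting out from 15 and coming back at 17: (NH4)2Ce(NO3)6 oxidation at the alkyne stage, where the propargylic carbinol does not ionise readily, should give 3-{(S)-3-hydroxy-3-methyl-5-[(1S,2R)-1,2,3-trimethylcyclohex-3-en-1-yl]pent-1-yn-1-yl}-2,5-dimethoxycyclohexa-2,5-diene-1,4-dione F8. Hydrogen over Pb(OAc)2-poisoned Pd/CaCO3 then reduces the quinone to the hydroquinone and the alkyne to the Z-alkene, giving 3-{(S,Z)-3-hydroxy-3-methyl-5-[(1S,2R)-1,2,3-trimethylcyclohex-3-en-1-yl]pent-1-en-1-yl}-2,5-dimethoxybenzene-1,4-diol F9. Neutral reoxidation with Ag2O gives quinone 17, which closes to 18 as in step 9.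

**Further compounds**

F1 | step 7 | (R)-4-(trimethylsilyl)but-3-yn-2-yl N,N-diisopropylcarbamate | C[Si](C)(C)C#C[C@@H](C)OC(=O)N(C(C)C)C(C)C
F2 | step 7 | (S)-3-methyl-1-(trimethylsilyl)-5-[(1S,2R)-1,2,3-trimethylcyclohex-3-en-1-yl]pent-1-yn-3-ol | C[Si](C)(C)C#C[C@](C)(CC[C@]1(C)CCC=C(C)[C@@H]1C)O
F3 | step 7 | (S)-3-methyl-5-[(1S,2R)-1,2,3-trimethylcyclohex-3-en-1-yl]pent-1-yn-3-ol | C#C[C@](C)(CC[C@]1(C)CCC=C(C)[C@@H]1C)O
F4 | step 1 | racemic (1R*,2S*)-1,2,3-trimethylcyclohex-3-ene-1-carbaldehyde (both enantiomers) | O=C[C@]1(C)CCC=C(C)[C@@H]1C.O=C[C@@]1(C)CCC=C(C)[C@H]1C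
F5 | step 1 | racemic [(1R*,2S*)-1,2,3-trimethylcyclohex-3-en-1-yl]methanol (both enantiomers) | OC[C@]1(C)CCC=C(C)[C@@H]1C.OC[C@@]1(C)CCC=C(C)[C@H]1C
F6 | step 1 | [(1R,2S)-1,2,3-trimethylcyclohex-3-en-1-yl]methyl (S)-2-methoxy-2-phenylacetate | CO[C@H](C(=O)OC[C@]1(C)CCC=C(C)[C@@H]1C)c1ccccc1
F7 | step 1 | [(1R,2S)-1,2,3-trimethylcyclohex-3-en-1-yl]methanol | OC[C@]1(C)CCC=C(C)[C@@H]1C
F8 | step 9 | 3-{(S)-3-hydroxy-3-methyl-5-[(1S,2R)-1,2,3-trimethylcyclohex-3-en-1-yl]pent-1-yn-1-yl}-2,5-dimethoxycyclohexa-2,5-diene-1,4-dione | COC1=CC(=O)C(OC)=C(C#C[C@](C)(CC[C@]2(C)CCC=C(C)[C@@H]2C)O)C1=O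
F9 | step 9 | 3-{(S,Z)-3-hydroxy-3-methyl-5-[(1S,2R)-1,2,3-trimethylcyclohex-3-en-1-yl]pent-1-en-1-yl}-2,5-dimethoxybenzene-1,4-diol | COc1cc(O)c(OC)c(/C=C\[C@](C)(CC[C@]2(C)CCC=C(C)[C@@H]2C)O)c1O
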